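**Retrosynthetic overview**

1. The target is epicatechin 3-O-gallate-(4β→8)-epicatechin 3-O-gallate-(4β→8)-catechin; the last operations are desilylation and removal of eighteen benzyl groups.
2. The strategy rests on the middle ring A, a pentasubstituted phloroglucinol ring: C8 carries top C4, C8a carries O1, C4a carries C4, C5 and C7 carry oxygen, and C6 carries H. It is built by benzannulation of cyclobutenone 20 with siloxyalkyne 9, which forms C8–C8a and C6–C7.
3. The middle ring C (O1–C2 and C3–C4) is then closed on the resulting o-benzylphenol 28 by a [4+2] of its o-quinone methide with the Z-enol gallate 23.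
4. Alkyne 9 comes from (−)-epicatechin by C4 alkynylation trans to the 3-O-gallate and acetylide oxidation/silylation. Cyclobutenone 20 comes from (+)-catechin by C8 bromination, Negishi coupling and a ketene–ethoxyacetylene [2+2].
5. Ring order: top and bottom flavans from the chiral pool, then middle ring A (step 16), then middle ring C (step 17).

Key step: step 16

Assumption: (−)-epicatechin, (+)-catechin, 3,4,5-tris(benzyloxy)benzoic acid, 3,4-bis(benzyloxy)benzaldehyde and ethoxyacetylene are taken as commercial. At C4 of an epicatechin unit, β means trans to the 3-oxygen and to the 2-aryl group. The sp3 ring carbon of 19 and 20 is an inconsequential mixture of epimers.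

**Route**

Step 1
Reactants: 1 (−)-epicatechin
Product: 2 5,7,3',4'-tetra-O-benzyl-(−)-epicatechin
Conditions: BnBr, K2CO3, DMF, 0 °C → rt
Reagents that add atoms: benzyl bromide, BrCc1ccccc1
Why: Williamson etherification in which K2CO3 deprotonates only the four phenols, so the 3-OH stays free and C2/C3 are untouched.

Step 2
Reactants: 2 5,7,3',4'-tetra-O-benzyl-(−)-epicatechin
Product: 3 4β-(2-ethoxyethoxy)-5,7,3',4'-tetra-O-benzylepicatechin
Conditions: DDQ, 2-ethoxyethanol, CH2Cl2, rt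
Reagents that add atoms: 2-ethoxyethanol, CCOCCO
Why: DDQ benzylic oxidation (hydride abstraction at C4 to the ring-A-stabilised cation) and capture by the alcohol on the face opposite the 2-aryl and 3-OH groups, which sets C4 as the β ether (3,4-trans).

Step 3
Reactants: 3 4β-(2-ethoxyethoxy)-5,7,3',4'-tetra-O-benzylepicatechin; 4 3,4,5-tris(benzyloxy)benzoic acid
Product: 5 4β-(2-ethoxyethoxy)-5,7,3',4'-tetra-O-benzylepicatechin 3-O-(3,4,5-tri-O-benzylgallate)
Conditions: DCC, DMAP, CH2Cl2, rt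
Reagents that add atoms: none
Why: Steglich esterification acylates the hindered axial 3-OH under neutral conditions that leave the acid-labile C4 ether in place.

Step 4
Reactants: 5 4β-(2-ethoxyethoxy)-5,7,3',4'-tetra-O-benzylepicatechin 3-O-(3,4,5-tri-O-benzylgallate)
Product: 6 4β-[(trimethylsilyl)ethynyl]-5,7,3',4'-tetra-O-benzylepicatechin 3-O-(3,4,5-tri-O-benzylgallate)
Conditions: TMS–C≡C–BF3K (3 equiv), BF3·OEt2, CH2Cl2/MeCN, −30 → 0 °C, high dilution
Reagents that add atoms: potassium (trimethylsilyl)ethynyltrifluoroborate, C[Si](C)(C)C#C[B-](F)(F)F.[K+]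
Why: Lewis-acid substitution of a benzylic ether by an alkynyltrifluoroborate (alkynylation of a stabilised benzylic cation); the gallate carbonyl bridges the C4 cation on the α face, so the alkynyl group should enter from the β face and set C4 trans to the 3-O-gallate.

Step 5
Reactants: 6 4β-[(trimethylsilyl)ethynyl]-5,7,3',4'-tetra-O-benzylepicatechin 3-O-(3,4,5-tri-O-benzylgallate)
Product: 7 4β-ethynyl-5,7,3',4'-tetra-O-benzylepicatechin 3-O-(3,4,5-tri-O-benzylgallate)
Conditions: TBAF, AcOH, THF, 0 °C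
Reagents that add atoms: none
Why: Fluoride protodesilylation of the alkynylsilane, buffered with acetic acid so that neither the gallate nor the propargylic C4–H is exposed to base.

Step 6
Reactants: 7 4β-ethynyl-5,7,3',4'-tetra-O-benzylepicatechin 3-O-(3,4,5-tri-O-benzylgallate)
Product: 9 4β-[(triisopropylsiloxy)ethynyl]-5,7,3',4'-tetra-O-benzylepicatechin 3-O-(3,4,5-tri-O-benzylgallate), via lithium ynolate 8 (not isolated)
Conditions: LiHMDS (1.1 equiv), THF, −78 °C; t-BuOOLi (from t-BuOOH and LiHMDS), −78 → −10 °C; TIPSOTf, −78 → 0 °C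
Reagents that add atoms: tert-butyl hydroperoxide, CC(C)(C)OO; triisopropylsilyl triflate, CC(C)[Si](C(C)C)(C(C)C)OS(=O)(=O)C(F)(F)F
Why: Julia oxidation of the lithium acetylide by lithium tert-butyl peroxide to the ynolate and O-silylation (Kozmin procedure); the non-enolisable, hindered gallate sits trans-diaxial to the alkyne and should tolerate the amide base at low temperature, and C4 is not deprotonated.

Step 7
Reactants: 10 (+)-catechin
Product: 11 5,7,3',4'-tetra-O-benzyl-(+)-catechin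
Conditions: BnBr, K2CO3, DMF, 0 °C → rt
Reagents that add atoms: benzyl bromide, BrCc1ccccc1
Why: Williamson etherification of the four phenols under carbonate, as in step 1, without epimerisation at C2.

Step 8
Reactants: 11 5,7,3',4'-tetra-O-benzyl-(+)-catechin
Product: 12 3,5,7,3',4'-penta-O-benzyl-(+)-catechin
Conditions: NaH, BnBr, DMF, 0 °C → rt
Reagents that add atoms: benzyl bromide, BrCc1ccccc1
Why: Williamson etherification of the secondary alkoxide, possible now that no free phenol can trigger ring opening at C2.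

Step 9
Reactants: 12 3,5,7,3',4'-penta-O-benzyl-(+)-catechin
Product: 13 8-bromo-3,5,7,3',4'-penta-O-benzylcatechin
Conditions: NBS, CH2Cl2, −40 °C → rt
Reagents that add atoms: N-bromosuccinimide, O=C1CCC(=O)N1Br
Why: Electrophilic aromatic bromination, which in benzylated catechins goes to C8, the more nucleophilic of the two open ring-A positions.

Step 10
Reactants: 13 8-bromo-3,5,7,3',4'-penta-O-benzylcatechin
Product: 14 ethyl 3-(penta-O-benzylcatechin-8-yl)propanoate
Conditions: BrZnCH2CH2CO2Et, Pd(OAc)2 (cat.), SPhos, THF, 60 °C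
Reagents that add atoms: (3-ethoxy-3-oxopropyl)zinc bromide, CCOC(=O)CC[Zn]Br
Why: Negishi sp2–sp3 coupling of a zinc homoenolate, with a bulky biarylphosphine to let the di-ortho-substituted, electron-rich aryl bromide undergo oxidative addition and to outrun β-hydride elimination.

Step 11
Reactants: 14 ethyl 3-(penta-O-benzylcatechin-8-yl)propanoate
Product: 15 3-(penta-O-benzylcatechin-8-yl)propanoic acid
Conditions: LiOH, THF/MeOH/H2O, rt; then dilute HCl
Reagents that add atoms: lithium hydroxide, [Li+].[OH-]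
Why: Saponification of an unhindered ethyl ester; benzyl ethers and both stereocentres are inert to hydroxide.

Step 12
Reactants: 15 3-(penta-O-benzylcatechin-8-yl)propanoic acid; 16 ethoxyacetylene
Product: 19 3-ethoxy-4-[(penta-O-benzylcatechin-8-yl)methyl]cyclobut-2-en-1-one, via acyl chloride 17 (not isolated), via ketene 18 (not isolated)
Conditions: 1-chloro-N,N,2-trimethylpropenylamine, CH2Cl2, 0 °C → rt; then slow addition to Et3N and 16 (5 equiv), CH2Cl2, rt → 40 °C
Reagents that add atoms: none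
Why: Neutral acid chloride formation (no Vilsmeier-type species that could formylate ring A), dehydrochlorination to the monoalkylketene and its [2+2] with the ynol ether, the ketene carbonyl carbon bonding to the terminal alkyne carbon; slow addition limits ketene dimerisation, and the new ring stereocentre is uncontrolled and is erased in step 16.

Step 13
Reactants: 19 3-ethoxy-4-[(penta-O-benzylcatechin-8-yl)methyl]cyclobut-2-en-1-one
Product: 20 3-benzyloxy-4-[(penta-O-benzylcatechin-8-yl)methyl]cyclobut-2-en-1-one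
Conditions: BnOH (10 equiv), PPTS (cat.), toluene, 40 °C, reduced pressure
Reagents that add atoms: benzyl alcohol, OCc1ccccc1
Why: Acid-catalysed transetherification of a vinylogous ester by addition–elimination at the alkoxy-bearing carbon, driven by removal of ethanol and run under weak acid so that the ring double bond does not move onto the substituted carbon.

Step 14
Reactants: 21 3,4-bis(benzyloxy)benzaldehyde
Product: 22 1,2-bis(benzyloxy)-4-ethynylbenzene
Conditions: dimethyl (1-diazo-2-oxopropyl)phosphonate, K2CO3, MeOH, rt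
Reagents that add atoms: dimethyl (1-diazo-2-oxopropyl)phosphonate, COP(=O)(OC)C(=[N+]=[N-])C(C)=O
Why: Seyferth–Gilbert homologation with the Ohira–Bestmann reagent converts the non-enolisable aryl aldehyde into the terminal alkyne under mild base.

Step 15
Reactants: 22 1,2-bis(benzyloxy)-4-ethynylbenzene; 4 3,4,5-tris(benzyloxy)benzoic acid
Product: 23 (Z)-2-[3,4-bis(benzyloxy)phenyl]ethenyl 3,4,5-tris(benzyloxy)benzoate
Conditions: Ru(2-methylallyl)2(dppb) (cat.), toluene, 65 °C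
Reagents that add atoms: none
Why: Ruthenium-catalysed anti-Markovnikov addition of a carboxylic acid to a terminal alkyne through a vinylidene complex, which delivers the enol ester with Z geometry.

Step 16
Reactants: 9 4β-[(triisopropylsiloxy)ethynyl]-5,7,3',4'-tetra-O-benzylepicatechin 3-O-(3,4,5-tri-O-benzylgallate); 20 3-benzyloxy-4-[(penta-O-benzylcatechin-8-yl)methyl]cyclobut-2-en-1-one
Product: 28 phenol carrying the new middle ring A between the top flavan (at C8) and the catechin-8-ylmethyl group (at C4a), via vinylketene 24 (not isolated), via alkenylcyclobutenone 25 (not isolated), via dienylketene 26 (not isolated), via cyclohexadienone 27 (not isolated)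
Conditions: 20 (1.3 equiv), toluene (degassed, 0.2 M), 80 °C then 110 °C, sealed tube, argon
Reagents that add atoms: none
Why: Heat cleaves the C1–C4 bond of 20 in a 4π electrocyclic opening (alkyl group turning outward) to the vinylketene 24, which undergoes a [2+2] with 9 in which the ketene carbon bonds to the nucleophilic alkyne carbon bearing the flavan and the ketene α-carbon bonds to the silyloxy carbon, giving 25. A second 4π opening gives the dienylketene 26, whose 6π electrocyclisation re-forms C8a–C4a within a six-membered ring (27), and tautomerisation gives the phenol 28. The closest known reaction is the Danheiser benzannulation of cyclobutenones with triisopropylsiloxyalkynes, which gives resorcinol monosilyl ethers. The one ring formed, the middle ring A, is closed by the 6π electrocyclisation after the [2+2] has made C8–C8a and C6–C7. No stereocentre is created; the propargylic top C4 takes no part in any pericyclic event, and the neutral thermal conditions leave it and the gallate alone. The step needs only the regiochemistry of the ketene–alkyne [2+2], secured by the polarisation of the siloxyalkyne, so the phenol oxygen ends between the carbon bearing the top unit and the carbon bearing the catechinylmethyl group and the three ring oxygens emerge as OH, OSi and OBn.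

Step 17
Reactants: 28 phenol from step 16; 23 (Z)-2-[3,4-bis(benzyloxy)phenyl]ethenyl 3,4,5-tris(benzyloxy)benzoate
Product: 30 fully benzylated trimer with the middle C7 oxygen as triisopropylsilyl ether, via o-quinone methide 29 (not isolated)
Conditions: Ag2O (3 equiv), 23 (3 equiv), 4 Å MS, CH2Cl2, rt, dark
Reagents that add atoms: none
Why: Proposed new method: Ag2O should oxidise the hindered phenol to the o-quinone methide 29 at the methylene (the top C4–H lies in the plane of the central ring and is not aligned for loss), and 29 should add the Z-enol ester in an inverse-demand hetero-Diels–Alder reaction, the closest known reaction being the [4+2] of o-quinone methides with styrenes and β-substituted styrenes to give flavans; the methide carbon C4 bonds to the acyloxy-bearing carbon because the developing positive charge is best placed on the benzylic carbon para to a benzyloxy group, suprafacial addition to the Z-alkene sets C2/C3 cis, endo addition to the methide whose aryl group is pushed syn to the carbonyl by the C5 benzyloxy group sets C4 trans to C3, and attack on the α face is expected because the top unit (C4–H toward the C7 silyl ether) holds its ring A over the β face, this facial and endo/exo control being the least secure element of the route.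

Step 18
Reactants: 30 fully benzylated trimer with the middle C7 oxygen as triisopropylsilyl ether
Product: 31 fully benzylated trimer with free middle C7–OH
Conditions: TBAF, AcOH, THF, 0 °C
Reagents that add atoms: none
Why: Fluoride cleavage of the aryl silyl ether, buffered so that the two gallate esters neither migrate nor cleave.

Step 19
Reactants: 31 fully benzylated trimer with free middle C7–OH
Product: 32 CNP0269915.2
Conditions: H2 (1 atm), Pd(OH)2/C, THF/MeOH/H2O, rt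
Reagents that add atoms: none
Why: Hydrogenolysis of all eighteen benzyl ethers under neutral conditions that should spare the interflavan bonds, the gallates and every stereocentre.

**Compound list**

1 | (−)-epicatechin | C1c2c(O)cc(O)cc2O[C@H](c2ccc(O)c(O)c2)[C@@H]1O | starting material
2 | 5,7,3',4'-tetra-O-benzyl-(−)-epicatechin | C1c2c(OCc9ccccc9)cc(OCc9ccccc9)cc2O[C@H](c2ccc(OCc9ccccc9)c(OCc9ccccc9)c2)[C@@H]1O | intermediate
3 | 4β-(2-ethoxyethoxy)-5,7,3',4'-tetra-O-benzylepicatechin (3,4-trans) | CCOCCO[C@H]3c4c(OCc9ccccc9)cc(OCc9ccccc9)cc4O[C@H](c8ccc(OCc9ccccc9)c(OCc9ccccc9)c8)[C@@H]3O | intermediate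
4 | 3,4,5-tris(benzyloxy)benzoic acid | OC(=O)c1cc(OCc9ccccc9)c(OCc9ccccc9)c(OCc9ccccc9)c1 | starting material
5 | 4β-(2-ethoxyethoxy)-5,7,3',4'-tetra-O-benzylepicatechin 3-O-(3,4,5-tri-O-benzylgallate) | CCOCCO[C@H]3c4c(OCc9ccccc9)cc(OCc9ccccc9)cc4O[C@H](c8ccc(OCc9ccccc9)c(OCc9ccccc9)c8)[C@@H]3OC(=O)c7cc(OCc9ccccc9)c(OCc9ccccc9)c(OCc9ccccc9)c7 | intermediate
6 | 4β-[(trimethylsilyl)ethynyl]-5,7,3',4'-tetra-O-benzylepicatechin 3-O-(3,4,5-tri-O-benzylgallate) | C[Si](C)(C)C#C[C@H]3c4c(OCc9ccccc9)cc(OCc9ccccc9)cc4O[C@H](c8ccc(OCc9ccccc9)c(OCc9ccccc9)c8)[C@@H]3OC(=O)c7cc(OCc9ccccc9)c(OCc9ccccc9)c(OCc9ccccc9)c7 | intermediate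
7 | 4β-ethynyl-5,7,3',4'-tetra-O-benzylepicatechin 3-O-(3,4,5-tri-O-benzylgallate) | C#C[C@H]3c4c(OCc9ccccc9)cc(OCc9ccccc9)cc4O[C@H](c8ccc(OCc9ccccc9)c(OCc9ccccc9)c8)[C@@H]3OC(=O)c7cc(OCc9ccccc9)c(OCc9ccccc9)c(OCc9ccccc9)c7 | intermediate
8 | lithium ynolate derived from 7 | [Li+].[O-]C#C[C@H]3c4c(OCc9ccccc9)cc(OCc9ccccc9)cc4O[C@H](c8ccc(OCc9ccccc9)c(OCc9ccccc9)c8)[C@@H]3OC(=O)c7cc(OCc9ccccc9)c(OCc9ccccc9)c(OCc9ccccc9)c7 | intermediate
9 | 4β-[(triisopropylsiloxy)ethynyl]-5,7,3',4'-tetra-O-benzylepicatechin 3-O-(3,4,5-tri-O-benzylgallate) | CC(C)[Si](C(C)C)(C(C)C)OC#C[C@H]3c4c(OCc9ccccc9)cc(OCc9ccccc9)cc4O[C@H](c8ccc(OCc9ccccc9)c(OCc9ccccc9)c8)[C@@H]3OC(=O)c7cc(OCc9ccccc9)c(OCc9ccccc9)c(OCc9ccccc9)c7 | intermediate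
10 | (+)-catechin | c1c(O)cc(O)c2c1O[C@H](c1ccc(O)c(O)c1)[C@@H](O)C2 | starting material
11 | 5,7,3',4'-tetra-O-benzyl-(+)-catechin | c1c(OCc9ccccc9)cc(OCc9ccccc9)c2c1O[C@H](c1ccc(OCc9ccccc9)c(OCc9ccccc9)c1)[C@@H](O)C2 | intermediate
12 | 3,5,7,3',4'-penta-O-benzyl-(+)-catechin | c1c(OCc9ccccc9)cc(OCc9ccccc9)c2c1O[C@H](c1ccc(OCc9ccccc9)c(OCc9ccccc9)c1)[C@@H](OCc9ccccc9)C2 | intermediate
13 | 8-bromo-3,5,7,3',4'-penta-O-benzylcatechin | Brc2c(OCc9ccccc9)cc(OCc9ccccc9)c3c2O[C@H](c8ccc(OCc9ccccc9)c(OCc9ccccc9)c8)[C@@H](OCc9ccccc9)C3 | intermediate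
14 | ethyl 3-(penta-O-benzylcatechin-8-yl)propanoate | CCOC(=O)CCc2c(OCc9ccccc9)cc(OCc9ccccc9)c3c2O[C@H](c8ccc(OCc9ccccc9)c(OCc9ccccc9)c8)[C@@H](OCc9ccccc9)C3 | intermediate
15 | 3-(penta-O-benzylcatechin-8-yl)propanoic acid | OC(=O)CCc2c(OCc9ccccc9)cc(OCc9ccccc9)c3c2O[C@H](c8ccc(OCc9ccccc9)c(OCc9ccccc9)c8)[C@@H](OCc9ccccc9)C3 | intermediate
16 | ethoxyacetylene | CCOC#C | starting material
17 | 3-(penta-O-benzylcatechin-8-yl)propanoyl chloride | O=C(Cl)CCc2c(OCc9ccccc9)cc(OCc9ccccc9)c3c2O[C@H](c8ccc(OCc9ccccc9)c(OCc9ccccc9)c8)[C@@H](OCc9ccccc9)C3 | intermediate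
18 | 4-(penta-O-benzylcatechin-8-yl)but-1-en-1-one (monoalkylketene) | O=C=CCc2c(OCc9ccccc9)cc(OCc9ccccc9)c3c2O[C@H](c8ccc(OCc9ccccc9)c(OCc9ccccc9)c8)[C@@H](OCc9ccccc9)C3 | intermediate
19 | 3-ethoxy-4-[(penta-O-benzylcatechin-8-yl)methyl]cyclobut-2-en-1-one (both epimers at ring C4) | CCOC1=CC(=O)C1Cc2c(OCc9ccccc9)cc(OCc9ccccc9)c3c2O[C@H](c8ccc(OCc9ccccc9)c(OCc9ccccc9)c8)[C@@H](OCc9ccccc9)C3 | intermediate
20 | 3-benzyloxy-4-[(penta-O-benzylcatechin-8-yl)methyl]cyclobut-2-en-1-one (both epimers at ring C4) | O=C1C=C(OCc9ccccc9)C1Cc2c(OCc9ccccc9)cc(OCc9ccccc9)c3c2O[C@H](c8ccc(OCc9ccccc9)c(OCc9ccccc9)c8)[C@@H](OCc9ccccc9)C3 | intermediate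
21 | 3,4-bis(benzyloxy)benzaldehyde | O=Cc1ccc(OCc9ccccc9)c(OCc9ccccc9)c1 | starting material
22 | 1,2-bis(benzyloxy)-4-ethynylbenzene | C#Cc1ccc(OCc9ccccc9)c(OCc9ccccc9)c1 | intermediate
23 | (Z)-2-[3,4-bis(benzyloxy)phenyl]ethenyl 3,4,5-tris(benzyloxy)benzoate | O=C(O/C=C\c1ccc(OCc9ccccc9)c(OCc9ccccc9)c1)c7cc(OCc9ccccc9)c(OCc9ccccc9)c(OCc9ccccc9)c7 | intermediate
24 | (Z)-3-benzyloxy-5-(penta-O-benzylcatechin-8-yl)penta-1,3-dien-1-one (vinylketene) | O=C=C/C(OCc9ccccc9)=C/Cc2c(OCc9ccccc9)cc(OCc9ccccc9)c3c2O[C@H](c8ccc(OCc9ccccc9)c(OCc9ccccc9)c8)[C@@H](OCc9ccccc9)C3 | intermediate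
25 | 2-(top flavan-4β-yl)-3-(triisopropylsiloxy)-4-[1-benzyloxy-3-(penta-O-benzylcatechin-8-yl)prop-1-enyl]cyclobut-2-en-1-one | O=C1C([C@H]3c4c(OCc9ccccc9)cc(OCc9ccccc9)cc4O[C@H](c8ccc(OCc9ccccc9)c(OCc9ccccc9)c8)[C@@H]3OC(=O)c7cc(OCc9ccccc9)c(OCc9ccccc9)c(OCc9ccccc9)c7)=C(O[Si](C(C)C)(C(C)C)C(C)C)C1/C(OCc9ccccc9)=C/Cc2c(OCc9ccccc9)cc(OCc9ccccc9)c3c2O[C@H](c8ccc(OCc9ccccc9)c(OCc9ccccc9)c8)[C@@H](OCc9ccccc9)C3 | intermediate
26 | dienylketene from ring opening of 25 (flavanyl-bearing carbon and C5 cis across the C7=C6 bond) | O=C=C([C@H]3c4c(OCc9ccccc9)cc(OCc9ccccc9)cc4O[C@H](c8ccc(OCc9ccccc9)c(OCc9ccccc9)c8)[C@@H]3OC(=O)c7cc(OCc9ccccc9)c(OCc9ccccc9)c(OCc9ccccc9)c7)/C(O[Si](C(C)C)(C(C)C)C(C)C)=C\C(OCc9ccccc9)=C\Cc2c(OCc9ccccc9)cc(OCc9ccccc9)c3c2O[C@H](c8ccc(OCc9ccccc9)c(OCc9ccccc9)c8)[C@@H](OCc9ccccc9)C3 | intermediate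
27 | 2-(top flavan-4β-yl)-3-(triisopropylsiloxy)-5-benzyloxy-6-[(penta-O-benzylcatechin-8-yl)methyl]cyclohexa-2,4-dien-1-one | O=C1C([C@H]3c4c(OCc9ccccc9)cc(OCc9ccccc9)cc4O[C@H](c8ccc(OCc9ccccc9)c(OCc9ccccc9)c8)[C@@H]3OC(=O)c7cc(OCc9ccccc9)c(OCc9ccccc9)c(OCc9ccccc9)c7)=C(O[Si](C(C)C)(C(C)C)C(C)C)C=C(OCc9ccccc9)C1Cc2c(OCc9ccccc9)cc(OCc9ccccc9)c3c2O[C@H](c8ccc(OCc9ccccc9)c(OCc9ccccc9)c8)[C@@H](OCc9ccccc9)C3 | intermediate
28 | 3-benzyloxy-2-[(penta-O-benzylcatechin-8-yl)methyl]-5-(triisopropylsiloxy)-6-[tetra-O-benzylepicatechin 3-O-(tri-O-benzylgallate)-4β-yl]phenol | Oc1c(Cc2c(OCc9ccccc9)cc(OCc9ccccc9)c3c2O[C@H](c8ccc(OCc9ccccc9)c(OCc9ccccc9)c8)[C@@H](OCc9ccccc9)C3)c(OCc9ccccc9)cc(O[Si](C(C)C)(C(C)C)C(C)C)c1[C@H]3c4c(OCc9ccccc9)cc(OCc9ccccc9)cc4O[C@H](c8ccc(OCc9ccccc9)c(OCc9ccccc9)c8)[C@@H]3OC(=O)c7cc(OCc9ccccc9)c(OCc9ccccc9)c(OCc9ccccc9)c7 | intermediate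
29 | o-quinone methide from 28 (catechinyl group on the methide carbon syn to the carbonyl) | O=C1C([C@H]3c4c(OCc9ccccc9)cc(OCc9ccccc9)cc4O[C@H](c8ccc(OCc9ccccc9)c(OCc9ccccc9)c8)[C@@H]3OC(=O)c7cc(OCc9ccccc9)c(OCc9ccccc9)c(OCc9ccccc9)c7)=C(O[Si](C(C)C)(C(C)C)C(C)C)C=C(OCc9ccccc9)/C1=C/c2c(OCc9ccccc9)cc(OCc9ccccc9)c3c2O[C@H](c8ccc(OCc9ccccc9)c(OCc9ccccc9)c8)[C@@H](OCc9ccccc9)C3 | intermediate
30 | octadeca-O-benzyl trimer with middle C7–O-triisopropylsilyl (middle unit 2,3-cis-3,4-trans, epicatechin configuration) | O=C(O[C@@H]1[C@@H](c2c(OCc9ccccc9)cc(OCc9ccccc9)c3c2O[C@H](c2ccc(OCc9ccccc9)c(OCc9ccccc9)c2)[C@@H](OCc9ccccc9)C3)c2c(OCc9ccccc9)cc(O[Si](C(C)C)(C(C)C)C(C)C)c([C@H]3c4c(OCc9ccccc9)cc(OCc9ccccc9)cc4O[C@H](c4ccc(OCc9ccccc9)c(OCc9ccccc9)c4)[C@@H]3OC(=O)c3cc(OCc9ccccc9)c(OCc9ccccc9)c(OCc9ccccc9)c3)c2O[C@@H]1c1ccc(OCc9ccccc9)c(OCc9ccccc9)c1)c1cc(OCc9ccccc9)c(OCc9ccccc9)c(OCc9ccccc9)c1 | intermediate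
31 | octadeca-O-benzyl trimer with free middle C7–OH | O=C(O[C@@H]1[C@@H](c2c(OCc9ccccc9)cc(OCc9ccccc9)c3c2O[C@H](c2ccc(OCc9ccccc9)c(OCc9ccccc9)c2)[C@@H](OCc9ccccc9)C3)c2c(OCc9ccccc9)cc(O)c([C@H]3c4c(OCc9ccccc9)cc(OCc9ccccc9)cc4O[C@H](c4ccc(OCc9ccccc9)c(OCc9ccccc9)c4)[C@@H]3OC(=O)c3cc(OCc9ccccc9)c(OCc9ccccc9)c(OCc9ccccc9)c3)c2O[C@@H]1c1ccc(OCc9ccccc9)c(OCc9ccccc9)c1)c1cc(OCc9ccccc9)c(OCc9ccccc9)c(OCc9ccccc9)c1 | intermediate
32 | CNP0269915.2, epicatechin 3-O-gallate-(4β→8)-epicatechin 3-O-gallate-(4β→8)-catechin | O=C(O[C@@H]1[C@@H](c2c(O)cc(O)c3c2O[C@H](c2ccc(O)c(O)c2)[C@@H](O)C3)c2c(O)cc(O)c([C@H]3c4c(O)cc(O)cc4O[C@H](c4ccc(O)c(O)c4)[C@@H]3OC(=O)c3cc(O)c(O)c(O)c3)c2O[C@@H]1c1ccc(O)c(O)c1)c1cc(O)c(O)c(O)c1 | target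

**Step count**

Total: 19 steps. Longest linear sequence: 11 steps (steps 7–13 and 16–19, from (+)-catechin).

**Steps most likely to fail**

Step 17. The cycloaddition may proceed stepwise through the benzylic cation with loss of the Z geometry (2,3-trans ring), may take the wrong endo/exo or facial course, or the oxidation may occur at the top C4–H instead of the methylene. The fallback sets out from 28 and 22 and comes back at 30. Alkyne 22 would be converted by trans-hydroboration with pinacolborane ([RhCl(cod)]2, P(i-Pr)3, Et3N) into (Z)-2-[3,4-bis(benzyloxy)phenyl]ethenylboronic acid pinacol ester F1. The quinone methide 29, generated from 28 as before, would take up F1 in a conjugate addition catalysed by 3,3'-dibromo-BINOL, with the enantiomer of the diol chosen to give the target C4 configuration; this should give the (Z)-1,3-diarylallyl phenol F2. Epoxidation of the Z-alkene with dimethyldioxirane, expected anti to the pentasubstituted ring under allylic 1,3-strain control, would give the cis-epoxide F3. The phenol would open F3 at the benzylic carbon with inversion (6-endo, cat. CSA) to the 2,3-cis-3,4-trans flavan-3-ol F4, and Steglich esterification of F4 with 4 (DCC, DMAP) gives 30.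

Step 16. Ring opening of the alkoxy-stabilised cyclobutenone may be too slow at temperatures the siloxyalkyne tolerates, the hindered partners may retard the [2+2], and the vinylketene may acylate the product phenol. The fallback sets out from 15 (with 9) and comes back at 28. Acid 15 would be homologated (CDI, then magnesium ethyl malonate) to ethyl 3-oxo-5-(penta-O-benzylcatechin-8-yl)pentanoate F5. Mitsunobu O-benzylation (BnOH, PPh3, DIAD) would give ethyl (E)-3-benzyloxy-5-(penta-O-benzylcatechin-8-yl)pent-2-enoate F6, and saponification would give (E)-3-benzyloxy-5-(penta-O-benzylcatechin-8-yl)pent-2-enoic acid F7. The α-chloroenamine of step 12 would convert F7 into the acid chloride F8. Slow addition of F8 to Et3N and 9 in toluene at room temperature would generate the same vinylketene 24 by 1,4-dehydrochlorination, with no four-membered ring to open, and warming would carry the adduct 25 on to 28.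

Step 13. Acid may move the ring double bond onto the substituted carbon, which would place the catechinylmethyl group para to the phenol after step 16, or may cleave the strained ring. The fallback sets out from 15 and comes back at 20. Benzyl alcohol, KH and trichloroethylene would give benzyl (E)-1,2-dichlorovinyl ether F9. Treatment of F9 with n-BuLi (2 equiv) at −78 °C and a methanol quench would give benzyloxyethyne F10, kept cold. The ketene 18, generated from 15 exactly as in step 12, would then be trapped by F10 at 0 °C in the same [2+2], giving 20 directly without any exchange at the enol ether.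

**Further compounds**

F1 | step 17 | (Z)-2-[3,4-bis(benzyloxy)phenyl]ethenylboronic acid pinacol ester | CC1(C)OB(/C=C\c2ccc(OCc9ccccc9)c(OCc9ccccc9)c2)OC1(C)C
F2 | step 17 | (Z)-1,3-diarylallyl phenol from conjugate addition to 29 | c1(ccc(OCc9ccccc9)c(OCc9ccccc9)c1)/C=C\[C@@H](c2c(OCc9ccccc9)cc(OCc9ccccc9)c3c2O[C@H](c2ccc(OCc9ccccc9)c(OCc9ccccc9)c2)[C@@H](OCc9ccccc9)C3)c2c(OCc9ccccc9)cc(O[Si](C(C)C)(C(C)C)C(C)C)c([C@H]3c4c(OCc9ccccc9)cc(OCc9ccccc9)cc4O[C@H](c4ccc(OCc9ccccc9)c(OCc9ccccc9)c4)[C@@H]3OC(=O)c3cc(OCc9ccccc9)c(OCc9ccccc9)c(OCc9ccccc9)c3)c2O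
F3 | step 17 | cis-epoxide of F2 | O1[C@@H]([C@@H]1c1ccc(OCc9ccccc9)c(OCc9ccccc9)c1)[C@@H](c2c(OCc9ccccc9)cc(OCc9ccccc9)c3c2O[C@H](c2ccc(OCc9ccccc9)c(OCc9ccccc9)c2)[C@@H](OCc9ccccc9)C3)c2c(OCc9ccccc9)cc(O[Si](C(C)C)(C(C)C)C(C)C)c([C@H]3c4c(OCc9ccccc9)cc(OCc9ccccc9)cc4O[C@H](c4ccc(OCc9ccccc9)c(OCc9ccccc9)c4)[C@@H]3OC(=O)c3cc(OCc9ccccc9)c(OCc9ccccc9)c(OCc9ccccc9)c3)c2O
F4 | step 17 | protected trimer with free middle 3-OH (2,3-cis-3,4-trans) | O[C@@H]1[C@@H](c2c(OCc9ccccc9)cc(OCc9ccccc9)c3c2O[C@H](c2ccc(OCc9ccccc9)c(OCc9ccccc9)c2)[C@@H](OCc9ccccc9)C3)c2c(OCc9ccccc9)cc(O[Si](C(C)C)(C(C)C)C(C)C)c([C@H]3c4c(OCc9ccccc9)cc(OCc9ccccc9)cc4O[C@H](c4ccc(OCc9ccccc9)c(OCc9ccccc9)c4)[C@@H]3OC(=O)c3cc(OCc9ccccc9)c(OCc9ccccc9)c(OCc9ccccc9)c3)c2O[C@@H]1c1ccc(OCc9ccccc9)c(OCc9ccccc9)c1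
F5 | step 16 | ethyl 3-oxo-5-(penta-O-benzylcatechin-8-yl)pentanoate | CCOC(=O)CC(=O)CCc2c(OCc9ccccc9)cc(OCc9ccccc9)c3c2O[C@H](c8ccc(OCc9ccccc9)c(OCc9ccccc9)c8)[C@@H](OCc9ccccc9)C3
F6 | step 16 | ethyl (E)-3-benzyloxy-5-(penta-O-benzylcatechin-8-yl)pent-2-enoate | CCOC(=O)/C=C(OCc9ccccc9)\CCc2c(OCc9ccccc9)cc(OCc9ccccc9)c3c2O[C@H](c8ccc(OCc9ccccc9)c(OCc9ccccc9)c8)[C@@H](OCc9ccccc9)C3
F7 | step 16 | (E)-3-benzyloxy-5-(penta-O-benzylcatechin-8-yl)pent-2-enoic acid | OC(=O)/C=C(OCc9ccccc9)\CCc2c(OCc9ccccc9)cc(OCc9ccccc9)c3c2O[C@H](c8ccc(OCc9ccccc9)c(OCc9ccccc9)c8)[C@@H](OCc9ccccc9)C3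
F8 | step 16 | (E)-3-benzyloxy-5-(penta-O-benzylcatechin-8-yl)pent-2-enoyl chloride | ClC(=O)/C=C(OCc9ccccc9)\CCc2c(OCc9ccccc9)cc(OCc9ccccc9)c3c2O[C@H](c8ccc(OCc9ccccc9)c(OCc9ccccc9)c8)[C@@H](OCc9ccccc9)C3
F9 | step 13 | benzyl (E)-1,2-dichlorovinyl ether | Cl/C=C(/Cl)OCc1ccccc1
F10 | step 13 | benzyloxyethyne | C#COCc1ccccc1
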